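**Plan**

Carotenoid numbering is used: ring C1 (CMe2), C2, C3 (OH), C4 (OH), C5 (Me), C6; chain C7 to C15 and C15′ to C1′.

- Retrosynthesis: cut C11=C12 and C11′=C12′ (Wittig: ring C15 salt 20 + C10 dialdehyde 25 + ψ-end C15 salt 24), then cut the ring bonds C4–C5 and C1–C6 together, leaving bromo aldehyde 6 (C1 to C4) and dienyne 12 (C5 to C11).
- Enabling feature: the tetrasubstituted ring alkene C5=C6 carries the carbinol C4 on C5 and the quaternary C1 on C6 and is conjugated through C6 with C7=C8. Read backwards, C5≡C6–C7=C8 is a 1,3-enyne, C4 an aldehyde carbon and C1 a tertiary radical, so one nickel centre can join C4 to C5 and then C6 to C1.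
- Forward: 6 (steps 1–4) and 12 (steps 5–7) are made, the ring arises in step 8, C4 is corrected (steps 9–10), salt 20 is made (steps 11–12), the ψ half 27 is built (steps 13–15), the chain is joined (step 16) and the silyl groups are removed (step 17).
- Stereochemistry: C3 from the catalytic asymmetric glyoxylate-ene reaction (step 1); C4 from substrate-controlled reduction of enone 15 (step 10); E alkenes from the starting materials, syn-hydrozirconation and Wittig olefination with thermal equilibration.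

Key step: step 8

Assumption: pseudoionone 21 is used as its (3E,5E) isomer, and 7 and 25 are taken as the commercial E and all-E compounds.

**Route**

Step 1
Reactants: 1 isobutylene (2-methylpropene); 2 ethyl glyoxylate
Product: 3 ethyl (2R)-2-hydroxy-4-methylpent-4-enoate
Conditions: (R)-BINOL (10 mol %), TiCl2(OiPr)2 (10 mol %), 4 Å MS, CH2Cl2, −30 °C
Reagents that add atoms: none
Why: Catalytic asymmetric glyoxylate-ene reaction, in which the (R)-BINOL–titanium Lewis acid activates the aldehyde and exposes one face, so that transfer of an allylic hydrogen of isobutylene should set the carbinol carbon (later ring C3) as R.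

Step 2
Reactants: 3 ethyl (2R)-2-hydroxy-4-methylpent-4-enoate
Product: 4 ethyl (2R)-2-[(tert-butyldimethylsilyl)oxy]-4-methylpent-4-enoate
Conditions: TBSCl, imidazole, DMF, rt
Reagents that add atoms: tert-butyldimethylsilyl chloride, CC(C)(C)[Si](C)(C)Cl
Why: Silyl ether formation that masks the secondary hydroxyl as a bulky, non-chelating group for steps 3 to 10 without touching the stereocentre.

Step 3
Reactants: 4 ethyl (2R)-2-[(tert-butyldimethylsilyl)oxy]-4-methylpent-4-enoate
Product: 5 ethyl (2R)-4-bromo-2-[(tert-butyldimethylsilyl)oxy]-4-methylpentanoate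
Conditions: Co(acac)2 (30 mol %), t-BuOOH (30 mol %), Et3SiH, TsBr, n-PrOH, rt
Reagents that add atoms: p-toluenesulfonyl bromide, Cc1ccc(cc1)S(=O)(=O)Br
Why: Markovnikov radical hydrobromination by metal-hydride hydrogen atom transfer, in which the cobalt hydride gives a hydrogen atom to the CH2 terminus and the tertiary radical takes bromine from TsBr, under neutral conditions that avoid the γ-lactonisation that ionic HBr addition to a pent-4-enoate would invite.

Step 4
Reactants: 5 ethyl (2R)-4-bromo-2-[(tert-butyldimethylsilyl)oxy]-4-methylpentanoate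
Product: 6 (2R)-4-bromo-2-[(tert-butyldimethylsilyl)oxy]-4-methylpentanal
Conditions: i-Bu2AlH (DIBAL-H, 1.1 equiv), CH2Cl2, −78 °C; Rochelle salt work-up
Reagents that add atoms: none
Why: Partial reduction of an ester to the aldehyde, where the α-silyloxy group stabilises the tetrahedral aluminate until work-up, and neither the tertiary bromide nor the α-stereocentre should be affected at −78 °C in the absence of base.

Step 5
Reactants: 7 (E)-3-methylpent-2-en-4-yn-1-ol
Product: 8 triethyl{[(2E)-3-methylpent-2-en-4-yn-1-yl]oxy}silane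
Conditions: Et3SiCl, imidazole, CH2Cl2, 0 °C
Reagents that add atoms: chlorotriethylsilane, CC[Si](Cl)(CC)CC
Why: Silyl ether formation; the primary triethylsilyl ether is inert to low-valent nickel as an allylic group and can later be removed in the presence of secondary tert-butyldimethylsilyl ethers.

Step 6
Reactants: 8 triethyl{[(2E)-3-methylpent-2-en-4-yn-1-yl]oxy}silane
Product: 10 triethyl{[(2E,4E)-5-iodo-3-methylpenta-2,4-dien-1-yl]oxy}silane, via alkenylzirconocene chloride 9 (not isolated)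
Conditions: Cp2Zr(H)Cl (1.3 equiv), THF, rt, dark; then I2, 0 °C
Reagents that add atoms: iodine, II
Why: Hydrozirconation–iodination, in which syn addition of Zr–H places zirconium on the terminal alkyne carbon and iodinolysis proceeds with retention, so the new alkene should be E and the existing E alkene is untouched.

Step 7
Reactants: 10 triethyl{[(2E,4E)-5-iodo-3-methylpenta-2,4-dien-1-yl]oxy}silane; 11 propyne
Product: 12 triethyl{[(2E,4E)-3-methylocta-2,4-dien-6-yn-1-yl]oxy}silane
Conditions: PdCl2(PPh3)2 (3 mol %), CuI (6 mol %), Et3N, THF, 0 °C to rt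
Reagents that add atoms: none
Why: Sonogashira coupling of an alkenyl iodide with a terminal alkyne, which proceeds with retention of the alkene geometry and delivers the methyl-capped 1,3-enyne needed in step 8.

Step 8
Reactants: 6 (2R)-4-bromo-2-[(tert-butyldimethylsilyl)oxy]-4-methylpentanal; 12 triethyl{[(2E,4E)-3-methylocta-2,4-dien-6-yn-1-yl]oxy}silane
Product: 14 (1S,6R)-6-[(tert-butyldimethylsilyl)oxy]-2,4,4-trimethyl-3-{(1E,3E)-3-methyl-5-[(triethylsilyl)oxy]penta-1,3-dien-1-yl}cyclohex-2-en-1-ol, via oxanickelacyclopentene 13 (not isolated)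
Conditions: Ni(cod)2 (15 mol %), 4,4′-di-tert-butyl-2,2′-bipyridine (18 mol %), Zn dust (3 equiv), ZnBr2 (20 mol %), DMA/THF, 25 °C, 6 added over 8 h to 12 (1.5 equiv); aq NH4Cl
Reagents that add atoms: none
Why: Proposed new method: zerovalent nickel should couple the aldehyde of 6 and the alkyne of 12 oxidatively to the oxanickelacyclopentene 13 (C4–C5 formed, nickel on C6), then zinc bromide takes the alkoxide from nickel, zinc reduces the alkenylnickel bromide to monovalent nickel, this abstracts the bromine atom of the pendant tertiary C1–Br, and the tertiary radical rebounds to nickel so that C6–C1 forms by reductive elimination from trivalent nickel. The closest known reaction types are the nickel-catalysed reductive coupling of aldehydes with 1,3-enynes, which places the new C–C bond on the alkyne carbon remote from the alkene, and the nickel-catalysed reductive cross-coupling of tertiary alkyl bromides with alkenyl or aryl halides, which builds quaternary carbons by the same radical capture and reductive elimination; new is their merger, with the nickelacycle in the role of the oxidative-addition complex. The six-membered ring closes in the second event, by C(sp2)–C(sp3) reductive elimination from a seven-membered nickelacycle made of nickel and C1 to C6, which is possible because the syn addition across the alkyne leaves C4 and nickel cis on C5=C6. The new stereocentre C4 is set in the oxidative cyclisation under Felkin–Anh control by the C3 silyloxy group and should be mainly 4S (3,4-cis), which is not the target configuration and is therefore corrected in steps 9 and 10, where both C4 epimers converge. The step needs regioselectivity, secured by the conjugation of C6 with C7=C8 in the enyne, and chemoselectivity for the aldehyde over the C–Br bond in the first event, for which 6 is added slowly to an excess of 12 so that the tertiary radical is formed only next to a nickel centre that already holds C6.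

Step 9
Reactants: 14 (1S,6R)-6-[(tert-butyldimethylsilyl)oxy]-2,4,4-trimethyl-3-{(1E,3E)-3-methyl-5-[(triethylsilyl)oxy]penta-1,3-dien-1-yl}cyclohex-2-en-1-ol
Product: 15 (6R)-6-[(tert-butyldimethylsilyl)oxy]-2,4,4-trimethyl-3-{(1E,3E)-3-methyl-5-[(triethylsilyl)oxy]penta-1,3-dien-1-yl}cyclohex-2-en-1-one
Conditions: activated MnO2 (20 equiv), CH2Cl2, rt
Reagents that add atoms: none
Why: Manganese dioxide oxidation of an allylic alcohol to the enone, which erases C4 so that either C4 epimer from step 8 converges on 15, while the silyl ethers and the C3 stereocentre should survive the neutral conditions.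

Step 10
Reactants: 15 (6R)-6-[(tert-butyldimethylsilyl)oxy]-2,4,4-trimethyl-3-{(1E,3E)-3-methyl-5-[(triethylsilyl)oxy]penta-1,3-dien-1-yl}cyclohex-2-en-1-one
Product: 16 (1R,6R)-6-[(tert-butyldimethylsilyl)oxy]-2,4,4-trimethyl-3-{(1E,3E)-3-methyl-5-[(triethylsilyl)oxy]penta-1,3-dien-1-yl}cyclohex-2-en-1-ol
Conditions: NaBH4, CeCl3·7H2O, MeOH/THF, −78 to −20 °C
Reagents that add atoms: none
Why: Luche reduction (1,2-reduction of an enone), in which the C3 silyloxy group sits equatorial to avoid the axial methyl on C1 and hydride should attack C4 axially from the face opposite that methyl, giving the equatorial, 3,4-trans (4R) alcohol.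

Step 11
Reactants: 16 (1R,6R)-6-[(tert-butyldimethylsilyl)oxy]-2,4,4-trimethyl-3-{(1E,3E)-3-methyl-5-[(triethylsilyl)oxy]penta-1,3-dien-1-yl}cyclohex-2-en-1-ol
Product: 18 (2E,4E)-5-{(3R,4R)-3,4-bis[(tert-butyldimethylsilyl)oxy]-2,6,6-trimethylcyclohex-1-en-1-yl}-3-methylpenta-2,4-dien-1-ol, via tris-silyl ether 17 (not isolated)
Conditions: TBSOTf, 2,6-lutidine, CH2Cl2, −78 °C; aqueous wash; then PPTS (cat.), MeOH/CH2Cl2, 0 °C
Reagents that add atoms: tert-butyldimethylsilyl triflate, CC(C)(C)[Si](C)(C)OS(=O)(=O)C(F)(F)F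
Why: Silyl ether formation at the hindered allylic C4 hydroxyl with the silyl triflate followed by acid-catalysed methanolysis, which should remove only the far more labile primary triethylsilyl ether and leaves both stereocentres unchanged.

Step 12
Reactants: 18 (2E,4E)-5-{(3R,4R)-3,4-bis[(tert-butyldimethylsilyl)oxy]-2,6,6-trimethylcyclohex-1-en-1-yl}-3-methylpenta-2,4-dien-1-ol
Product: 20 [(2E,4E)-5-{(3R,4R)-3,4-bis[(tert-butyldimethylsilyl)oxy]-2,6,6-trimethylcyclohex-1-en-1-yl}-3-methylpenta-2,4-dien-1-yl]triphenylphosphonium bromide, via allylic bromide 19 (not isolated)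
Conditions: CBr4 (1.2 equiv), PPh3 (1.2 equiv), 2,6-lutidine (0.2 equiv), CH2Cl2, −20 °C; then PPh3 (1.5 equiv), rt, dark
Reagents that add atoms: carbon tetrabromide, BrC(Br)(Br)Br; triphenylphosphine, c1ccc(cc1)P(c1ccccc1)c1ccccc1
Why: Appel bromination of the primary allylic alcohol followed by SN2 quaternisation of PPh3 (phosphonium salt formation), chosen over HBr so that the acid-labile allylic C4 silyl ether is not ionised.

Step 13
Reactants: 21 (3E,5E)-6,10-dimethylundeca-3,5,9-trien-2-one (pseudoionone); 22 vinylmagnesium bromide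
Product: 23 (4E,6E)-3,7,11-trimethyldodeca-1,4,6,10-tetraen-3-ol (racemic)
Conditions: THF, −20 to 0 °C; aq NH4Cl
Reagents that add atoms: none
Why: Grignard 1,2-addition to the ketone carbonyl of the dienone, which gives the tertiary vinyl carbinol as a racemate, acceptable because this centre becomes sp2 in step 14.

Step 14
Reactants: 23 (4E,6E)-3,7,11-trimethyldodeca-1,4,6,10-tetraen-3-ol
Product: 24 [(2E,4E,6E)-3,7,11-trimethyldodeca-2,4,6,10-tetraen-1-yl]triphenylphosphonium bromide
Conditions: PPh3·HBr, MeOH, 0 °C to rt; crystallisation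
Reagents that add atoms: triphenylphosphine hydrobromide, [Br-].c1ccc(cc1)[PH+](c1ccccc1)c1ccccc1
Why: Acid-mediated allylic transposition with capture by PPh3 (phosphonium salt formation from a tertiary vinyl carbinol), in which the delocalised cation is trapped at its primary terminus to give the conjugated salt, the 2E isomer being secured by crystallisation.

Step 15
Reactants: 24 [(2E,4E,6E)-3,7,11-trimethyldodeca-2,4,6,10-tetraen-1-yl]triphenylphosphonium bromide; 25 (2E,4E,6E)-2,7-dimethylocta-2,4,6-trienedial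
Product: 27 (2E,4E,6E,8E,10E,12E,14E)-2,7,11,15,19-pentamethylicosa-2,4,6,8,10,12,14,18-octaenal, via 8Z aldehyde 26 (not isolated)
Conditions: NaOMe, MeOH/CH2Cl2, 0 °C to rt, 24 added slowly to 25 (3 equiv), dark; then heptane, 90 °C
Reagents that add atoms: none
Why: Wittig olefination of one aldehyde of the dialdehyde, used in excess so that mono-olefination should prevail over the less electrophilic product aldehyde, the new alkene forming as an E/Z mixture whose hindered Z isomer 26 should isomerise thermally to the E form.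

Step 16
Reactants: 20 [(2E,4E)-5-{(3R,4R)-3,4-bis[(tert-butyldimethylsilyl)oxy]-2,6,6-trimethylcyclohex-1-en-1-yl}-3-methylpenta-2,4-dien-1-yl]triphenylphosphonium bromide; 27 (2E,4E,6E,8E,10E,12E,14E)-2,7,11,15,19-pentamethylicosa-2,4,6,8,10,12,14,18-octaenal
Product: 29 (3R,4R)-3,4-bis[(tert-butyldimethylsilyl)oxy]-β,ψ-carotene (all-E), via 11Z bis-silyl ether 28 (not isolated)
Conditions: NaOMe, MeOH/CH2Cl2, 0 °C to rt, dark, argon; then heptane, 90 °C
Reagents that add atoms: none
Why: Wittig olefination that joins the ring C15 ylide to the C25 aldehyde at C11=C12, the silyl ethers tolerating methoxide and the sterically hindered 11Z isomer 28 being expected to equilibrate thermally to the all-E polyene.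

Step 17
Reactants: 29 (3R,4R)-3,4-bis[(tert-butyldimethylsilyl)oxy]-β,ψ-carotene
Product: 30 (3R,4R)-β,ψ-carotene-3,4-diol (all-E)
Conditions: Bu4NF, AcOH (1:1), THF, 0 °C to rt, dark, argon
Reagents that add atoms: none
Why: Fluoride-mediated desilylation under buffered conditions, which should free both hydroxyls without acid that would ionise the allylic C4 hydroxyl and without change at C3 or C4.

**Compound list**

1 | isobutylene (2-methylpropene) | CC(C)=C | starting material
2 | ethyl glyoxylate | CCOC(=O)C=O | starting material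
3 | ethyl (2R)-2-hydroxy-4-methylpent-4-enoate | CCOC(=O)[C@H](O)CC(C)=C | intermediate
4 | ethyl (2R)-2-[(tert-butyldimethylsilyl)oxy]-4-methylpent-4-enoate | CCOC(=O)[C@H](O[Si](C)(C)C(C)(C)C)CC(C)=C | intermediate
5 | ethyl (2R)-4-bromo-2-[(tert-butyldimethylsilyl)oxy]-4-methylpentanoate | CCOC(=O)[C@H](O[Si](C)(C)C(C)(C)C)CC(C)(C)Br | intermediate
6 | (2R)-4-bromo-2-[(tert-butyldimethylsilyl)oxy]-4-methylpentanal | O=C[C@H](O[Si](C)(C)C(C)(C)C)CC(C)(C)Br | intermediate
7 | (E)-3-methylpent-2-en-4-yn-1-ol | C#C/C(C)=C/CO | starting material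
8 | triethyl{[(2E)-3-methylpent-2-en-4-yn-1-yl]oxy}silane | C#C/C(C)=C/CO[Si](CC)(CC)CC | intermediate
9 | chlorobis(cyclopentadienyl){(1E,3E)-3-methyl-5-[(triethylsilyl)oxy]penta-1,3-dien-1-yl}zirconium, not isolated (cyclopentadienyl rings written σ-bound in the SMILES) | Cl[Zr](/C=C/C(C)=C/CO[Si](CC)(CC)CC)(C1C=CC=C1)C1C=CC=C1 | intermediate
10 | triethyl{[(2E,4E)-5-iodo-3-methylpenta-2,4-dien-1-yl]oxy}silane | I/C=C/C(C)=C/CO[Si](CC)(CC)CC | intermediate
11 | propyne | CC#C | starting material
12 | triethyl{[(2E,4E)-3-methylocta-2,4-dien-6-yn-1-yl]oxy}silane | CC#C/C=C/C(C)=C/CO[Si](CC)(CC)CC | intermediate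
13 | oxanickelacyclopentene from 6 and 12, not isolated: five-membered ring Ni–O–C4–C5=C6, with C4 (S) bearing the (R)-CH(OTBS)CH2CMe2Br chain, C5 the methyl group and C6 the dienyl chain (bipyridine ligand on nickel not drawn) | CC1=C(/C=C/C(C)=C/CO[Si](CC)(CC)CC)[Ni]O[C@@H]1[C@@H](CC(C)(C)Br)O[Si](C)(C)C(C)(C)C | intermediate
14 | (1S,6R)-6-[(tert-butyldimethylsilyl)oxy]-2,4,4-trimethyl-3-{(1E,3E)-3-methyl-5-[(triethylsilyl)oxy]penta-1,3-dien-1-yl}cyclohex-2-en-1-ol (3,4-cis) | CC[Si](CC)(CC)OC/C=C(C)/C=C/C1=C(C)[C@H](O)[C@H](O[Si](C)(C)C(C)(C)C)CC1(C)C | intermediate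
15 | (6R)-6-[(tert-butyldimethylsilyl)oxy]-2,4,4-trimethyl-3-{(1E,3E)-3-methyl-5-[(triethylsilyl)oxy]penta-1,3-dien-1-yl}cyclohex-2-en-1-one | CC[Si](CC)(CC)OC/C=C(C)/C=C/C1=C(C)C(=O)[C@H](O[Si](C)(C)C(C)(C)C)CC1(C)C | intermediate
16 | (1R,6R)-6-[(tert-butyldimethylsilyl)oxy]-2,4,4-trimethyl-3-{(1E,3E)-3-methyl-5-[(triethylsilyl)oxy]penta-1,3-dien-1-yl}cyclohex-2-en-1-ol (3,4-trans) | CC[Si](CC)(CC)OC/C=C(C)/C=C/C1=C(C)[C@@H](O)[C@H](O[Si](C)(C)C(C)(C)C)CC1(C)C | intermediate
17 | {[(2E,4E)-5-{(3R,4R)-3,4-bis[(tert-butyldimethylsilyl)oxy]-2,6,6-trimethylcyclohex-1-en-1-yl}-3-methylpenta-2,4-dien-1-yl]oxy}triethylsilane, not isolated | CC[Si](CC)(CC)OC/C=C(C)/C=C/C1=C(C)[C@@H](O[Si](C)(C)C(C)(C)C)[C@H](O[Si](C)(C)C(C)(C)C)CC1(C)C | intermediate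
18 | (2E,4E)-5-{(3R,4R)-3,4-bis[(tert-butyldimethylsilyl)oxy]-2,6,6-trimethylcyclohex-1-en-1-yl}-3-methylpenta-2,4-dien-1-ol | OC/C=C(C)/C=C/C1=C(C)[C@@H](O[Si](C)(C)C(C)(C)C)[C@H](O[Si](C)(C)C(C)(C)C)CC1(C)C | intermediate
19 | (3R,4R)-1-[(1E,3E)-5-bromo-3-methylpenta-1,3-dien-1-yl]-3,4-bis[(tert-butyldimethylsilyl)oxy]-2,6,6-trimethylcyclohex-1-ene, not isolated | BrC/C=C(C)/C=C/C1=C(C)[C@@H](O[Si](C)(C)C(C)(C)C)[C@H](O[Si](C)(C)C(C)(C)C)CC1(C)C | intermediate
20 | [(2E,4E)-5-{(3R,4R)-3,4-bis[(tert-butyldimethylsilyl)oxy]-2,6,6-trimethylcyclohex-1-en-1-yl}-3-methylpenta-2,4-dien-1-yl]triphenylphosphonium bromide | [Br-].c1ccccc1[P+](c1ccccc1)(c1ccccc1)C/C=C(C)/C=C/C1=C(C)[C@@H](O[Si](C)(C)C(C)(C)C)[C@H](O[Si](C)(C)C(C)(C)C)CC1(C)C | intermediate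
21 | (3E,5E)-6,10-dimethylundeca-3,5,9-trien-2-one (pseudoionone) | CC(=O)/C=C/C=C(C)/CCC=C(C)C | starting material
22 | vinylmagnesium bromide | C=C[Mg]Br | starting material
23 | (4E,6E)-3,7,11-trimethyldodeca-1,4,6,10-tetraen-3-ol (racemic) | C=CC(C)(O)/C=C/C=C(C)/CCC=C(C)C | intermediate
24 | [(2E,4E,6E)-3,7,11-trimethyldodeca-2,4,6,10-tetraen-1-yl]triphenylphosphonium bromide | [Br-].CC(C)=CCC/C(C)=C/C=C/C(C)=C/C[P+](c1ccccc1)(c1ccccc1)c1ccccc1 | intermediate
25 | (2E,4E,6E)-2,7-dimethylocta-2,4,6-trienedial | O=C/C(C)=C/C=C/C=C(C)/C=O | starting material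
26 | (2E,4E,6E,8Z,10E,12E,14E)-2,7,11,15,19-pentamethylicosa-2,4,6,8,10,12,14,18-octaenal, not isolated | CC(C)=CCC/C(C)=C/C=C/C(C)=C/C=C\C(C)=C\C=C\C=C(C)\C=O | intermediate
27 | (2E,4E,6E,8E,10E,12E,14E)-2,7,11,15,19-pentamethylicosa-2,4,6,8,10,12,14,18-octaenal | CC(C)=CCC/C(C)=C/C=C/C(C)=C/C=C/C(C)=C/C=C/C=C(C)/C=O | intermediate
28 | (11Z,3R,4R)-3,4-bis[(tert-butyldimethylsilyl)oxy]-β,ψ-carotene, not isolated | CC(C)=CCC/C(C)=C/C=C/C(C)=C/C=C/C(C)=C/C=C/C=C(C)/C=C\C=C(C)\C=C\C1=C(C)[C@@H](O[Si](C)(C)C(C)(C)C)[C@H](O[Si](C)(C)C(C)(C)C)CC1(C)C | intermediate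
29 | (3R,4R)-3,4-bis[(tert-butyldimethylsilyl)oxy]-β,ψ-carotene (all-E) | CC(C)=CCC/C(C)=C/C=C/C(C)=C/C=C/C(C)=C/C=C/C=C(C)/C=C/C=C(C)/C=C/C1=C(C)[C@@H](O[Si](C)(C)C(C)(C)C)[C@H](O[Si](C)(C)C(C)(C)C)CC1(C)C | intermediate
30 | (3R,4R)-β,ψ-carotene-3,4-diol (all-E) | CC(C)=CCC/C(C)=C/C=C/C(C)=C/C=C/C(C)=C/C=C/C=C(C)/C=C/C=C(C)/C=C/C1=C(C)[C@@H](O)[C@H](O)CC1(C)C | target

**Summary**

Total step count: 17.
Longest linear sequence: 11 steps (steps 1–4, 8–12, 16 and 17).

**Steps most likely to fail**

Step 8 (proposed new method). The tertiary C–Br bond may be activated by low-valent nickel before the aldehyde–enyne oxidative cyclisation, leading to elimination or reduction, or the enyne may be oligomerised by nickel. The fallback makes the two bonds in separate, known operations and sets out from 4 and 10. Ester 4 is reduced with i-Bu2AlH at −78 °C to (2R)-2-[(tert-butyldimethylsilyl)oxy]-4-methylpent-4-enal F1. Iodide 10 is coupled with ethynylzinc bromide under Pd(PPh3)4 catalysis (Negishi coupling) to triethyl{[(2E,4E)-3-methylhepta-2,4-dien-6-yn-1-yl]oxy}silane F2. The lithium acetylide of F2 (n-BuLi, THF, −78 °C) adds to F1 under Felkin–Anh control and forms C4–C5 in the propargylic alcohol (2E,4E,8S,9R)-9-[(tert-butyldimethylsilyl)oxy]-3,11-dimethyl-1-[(triethylsilyl)oxy]dodeca-2,4,11-trien-6-yn-8-ol F3. Copper-catalysed anti-carbomagnesiation (MeMgBr, CuI), directed by the magnesium alkoxide, followed by iodinolysis puts the methyl group on C5 and iodine on C6 cis to C4, giving (2E,4E,6Z,8S,9R)-9-[(tert-butyldimethylsilyl)oxy]-6-iodo-3,7,11-trimethyl-1-[(triethylsilyl)oxy]dodeca-2,4,6,11-tetraen-8-ol F4. A reductive Heck cyclisation (Pd(OAc)2, PPh3, HCO2Na, DMF, 80 °C) closes C6–C1 in the 6-exo-trig mode onto the isopropenyl group, the neopentylpalladium intermediate being reduced by formate to the second methyl group, and the fallback comes back to the route at 14.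

Step 10. Hydride may be delivered to the wrong face of enone 15, giving the 3,4-cis alcohol again. The fallback replaces substrate-controlled external delivery by hydroxyl-directed internal delivery and sets out from 15. Aqueous HF in MeCN at 0 °C removes both silyl groups to give (6R)-6-hydroxy-3-[(1E,3E)-5-hydroxy-3-methylpenta-1,3-dien-1-yl]-2,4,4-trimethylcyclohex-2-en-1-one F5. Me4NBH(OAc)3 in AcOH/MeCN at −30 °C binds the C3 hydroxyl and delivers hydride to C4 from the same face, which should give the 3,4-trans triol (1R,2R)-4-[(1E,3E)-5-hydroxy-3-methylpenta-1,3-dien-1-yl]-3,5,5-trimethylcyclohex-3-ene-1,2-diol F6. Exhaustive silylation (TBSOTf, 2,6-lutidine) gives tert-butyl{[(2E,4E)-5-{(3R,4R)-3,4-bis[(tert-butyldimethylsilyl)oxy]-2,6,6-trimethylcyclohex-1-en-1-yl}-3-methylpenta-2,4-dien-1-yl]oxy}dimethylsilane F7, and HF·pyridine/pyridine in THF at 0 °C frees only the primary alcohol, so the fallback comes back to the route at 18.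

Step 15. The ylide may react a second time with the product aldehyde, consuming 24 in a double olefination. The fallback removes the second aldehyde from play and sets out from 25. The dialdehyde is desymmetrised with 2,2-dimethylpropane-1,3-diol (1 equiv, PPTS, toluene) to the mono-acetal (2E,4E,6E)-7-(5,5-dimethyl-1,3-dioxan-2-yl)-2-methylocta-2,4,6-trienal F8, with unreacted 25 and bis-acetal recycled. Wittig olefination of F8 with 24 under the conditions of step 15 gives 5,5-dimethyl-2-[(1E,3E,5E,7E,9E,11E,13E)-1,6,10,14,18-pentamethylnonadeca-1,3,5,7,9,11,13,17-octaen-1-yl]-1,3-dioxane F9, and mild aqueous acid (PPTS, acetone/water) releases the aldehyde, so the fallback comes back to the route at 27.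

**Further compounds**

F1 | step 8 | (2R)-2-[(tert-butyldimethylsilyl)oxy]-4-methylpent-4-enal | O=C[C@H](O[Si](C)(C)C(C)(C)C)CC(C)=C
F2 | step 8 | triethyl{[(2E,4E)-3-methylhepta-2,4-dien-6-yn-1-yl]oxy}silane | C#C/C=C/C(C)=C/CO[Si](CC)(CC)CC
F3 | step 8 | (2E,4E,8S,9R)-9-[(tert-butyldimethylsilyl)oxy]-3,11-dimethyl-1-[(triethylsilyl)oxy]dodeca-2,4,11-trien-6-yn-8-ol | C=C(C)C[C@@H](O[Si](C)(C)C(C)(C)C)[C@@H](O)C#C/C=C/C(C)=C/CO[Si](CC)(CC)CC
F4 | step 8 | (2E,4E,6Z,8S,9R)-9-[(tert-butyldimethylsilyl)oxy]-6-iodo-3,7,11-trimethyl-1-[(triethylsilyl)oxy]dodeca-2,4,6,11-tetraen-8-ol | C=C(C)C[C@@H](O[Si](C)(C)C(C)(C)C)[C@@H](O)/C(C)=C(I)/C=C/C(C)=C/CO[Si](CC)(CC)CC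
F5 | step 10 | (6R)-6-hydroxy-3-[(1E,3E)-5-hydroxy-3-methylpenta-1,3-dien-1-yl]-2,4,4-trimethylcyclohex-2-en-1-one | OC/C=C(C)/C=C/C1=C(C)C(=O)[C@H](O)CC1(C)C
F6 | step 10 | (1R,2R)-4-[(1E,3E)-5-hydroxy-3-methylpenta-1,3-dien-1-yl]-3,5,5-trimethylcyclohex-3-ene-1,2-diol | OC/C=C(C)/C=C/C1=C(C)[C@@H](O)[C@H](O)CC1(C)C
F7 | step 10 | tert-butyl{[(2E,4E)-5-{(3R,4R)-3,4-bis[(tert-butyldimethylsilyl)oxy]-2,6,6-trimethylcyclohex-1-en-1-yl}-3-methylpenta-2,4-dien-1-yl]oxy}dimethylsilane | CC(C)(C)[Si](C)(C)OC/C=C(C)/C=C/C1=C(C)[C@@H](O[Si](C)(C)C(C)(C)C)[C@H](O[Si](C)(C)C(C)(C)C)CC1(C)C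
F8 | step 15 | (2E,4E,6E)-7-(5,5-dimethyl-1,3-dioxan-2-yl)-2-methylocta-2,4,6-trienal | O=C/C(C)=C/C=C/C=C(C)/C1OCC(C)(C)CO1
F9 | step 15 | 5,5-dimethyl-2-[(1E,3E,5E,7E,9E,11E,13E)-1,6,10,14,18-pentamethylnonadeca-1,3,5,7,9,11,13,17-octaen-1-yl]-1,3-dioxane | CC(C)=CCC/C(C)=C/C=C/C(C)=C/C=C/C(C)=C/C=C/C=C(C)/C1OCC(C)(C)CO1
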